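**Plan**

- Retrosynthesis: first the three O–CH3 bonds that mask the phenols; then the chain C–C bond lying five carbons from ring B and seven carbons from ring A, carried as a C=C (ring-closing metathesis of a hex-5-enyl chain on ring B with an oct-7-enyl chain on ring A); then the diaryl ether C–O bond; last the two aryl–CH2 bonds.
- Forward: each ring receives its ω-alkenyl chain by a Negishi coupling, the rings are joined through oxygen by an Ullmann coupling, the 20-membered ring is closed by metathesis and saturated in the same flask, and the methyl ethers are cleaved last.
- Enabling feature: the tether between C5 of ring A and C4 of ring B is an unbranched (CH2)12 chain with no heteroatom or stereocentre, so one of its C–C bonds can pass through the alkene oxidation level and leave no trace. The Ar–O–Ar hinge (meta on ring A, para on ring B) turns both chain ends toward each other.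
- Stereochemistry: the target has no stereocentre; the only stereo element on the way, the E/Z geometry of the ring alkene, is erased by hydrogenation.

Key step: step 4

Remark: the ring alkene formed in the key step is expected as an E/Z mixture; its SMILES is written without double-bond geometry because both isomers give the same saturated ring.

**Route**

Step 1
Reactants: 1 4-bromo-2,6-dimethoxyphenol; 2 6-bromohex-1-ene
Product: 4 4-(hex-5-en-1-yl)-2,6-dimethoxyphenol, via hex-5-en-1-ylzinc bromide 3 (not isolated)
Conditions: 2, Zn dust, LiCl, THF, 50 °C; then 1, Pd(OAc)2 (2 mol%), SPhos (4 mol%), THF, 25 °C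
Reagents that add atoms: none
Why: Negishi coupling, in which zinc inserts into the primary C–Br bond of 2 and the SPhos-ligated zerovalent palladium formed from Pd(OAc)2 adds to the aryl C–Br bond of 1, transmetalates with 3 and reductively eliminates faster than the weakly basic alkylzinc is protonated by the free phenol or the primary alkylpalladium loses a β-hydride.

Step 2
Reactants: 5 1-bromo-3-iodo-5-methoxybenzene; 6 8-bromooct-1-ene
Product: 8 1-bromo-3-methoxy-5-(oct-7-en-1-yl)benzene, via oct-7-en-1-ylzinc bromide 7 (not isolated)
Conditions: 6, Zn dust, LiCl, THF, 50 °C; then 5, PdCl2(dppf) (2 mol%), THF, 0 °C to rt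
Reagents that add atoms: none
Why: Site-selective Negishi coupling, since oxidative addition of zerovalent palladium to the C–I bond of 5 is far faster than to its C–Br bond at room temperature, so one equivalent of 7 should alkylate only the iodide position and keep the bromide for the ether coupling.

Step 3
Reactants: 4 4-(hex-5-en-1-yl)-2,6-dimethoxyphenol; 8 1-bromo-3-methoxy-5-(oct-7-en-1-yl)benzene
Product: 9 5-(hex-5-en-1-yl)-1,3-dimethoxy-2-[3-methoxy-5-(oct-7-en-1-yl)phenoxy]benzene
Conditions: CuI (10 mol%), picolinic acid (20 mol%), K3PO4, DMSO, 90 °C
Reagents that add atoms: none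
Why: Ullmann diaryl ether coupling, in which the picolinate complex of monovalent copper binds the hindered but electron-rich phenoxide of 4 and substitutes the unhindered aryl bromide 8, the doubly ortho-substituted partner being placed on the nucleophile side where such hindrance is tolerated best, while terminal alkenes and methyl ethers stay inert.

Step 4
Reactants: 9 5-(hex-5-en-1-yl)-1,3-dimethoxy-2-[3-methoxy-5-(oct-7-en-1-yl)phenoxy]benzene
Product: 11 1⁵,3²,3⁶-trimethoxy-2-oxa-1(1,3),3(1,4)-dibenzenacyclopentadecaphane (saturated 20-membered diaryl ether macrocycle), via ring alkene trimethyl ether 10 (not isolated)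
Conditions: second-generation Grubbs catalyst RuCl2(=CHPh)(PCy3)(H2IMes) (5 mol%), CH2Cl2 (1 mM), 40 °C; then concentrate, EtOAc, 10% Pd/C, H2 (1 atm), rt
Reagents that add atoms: none
Why: The benzylidene of the catalyst exchanges with one terminal alkene of 9 to give a chain-end ruthenium alkylidene, which adds to the other terminal alkene through a ruthenacyclobutane ([2+2] cycloaddition, then cycloreversion) and releases ethene, whose loss drives the closure, after which Pd/C and H2 saturate the new C=C. The closest known reaction type is ring-closing olefin metathesis of α,ω-dienes to macrocyclic diaryl ethers and cyclophanes followed by catalytic hydrogenation. The 20-membered ring closes as a macrocyclization in which the new C=C lies inside the ring and links the fifth chain carbon from ring B to the seventh from ring A. No stereocentre is formed, and the E/Z geometry of 10 is removed by the hydrogenation. The step needs ring closure to win over intermolecular metathesis, which high dilution, two equally reactive unhindered terminal alkenes, the reversibility of metathesis (acyclic oligomers can back-bite to the unstrained ring) and the bent Ar–O–Ar hinge that points both chains to the same side should secure. No other alkene is present to compete, and neither catalyst touches the aryl ethers.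

Step 5
Reactants: 11 1⁵,3²,3⁶-trimethoxy-2-oxa-1(1,3),3(1,4)-dibenzenacyclopentadecaphane
Product: 12 2-oxa-1(1,3),3(1,4)-dibenzenacyclopentadecaphane-1⁵,3²,3⁶-triol (CNP0314249.0)
Conditions: BBr3 (6 equiv), CH2Cl2, −78 °C to rt; then H2O
Reagents that add atoms: none
Why: Lewis acid-mediated aryl methyl ether cleavage, in which BBr3 coordinates each methoxy oxygen and bromide attacks the methyl carbon in an SN2 step, whereas the diaryl ether oxygen bears no sp3 carbon and should survive, and hydrolysis of the aryl borates releases the three phenols.

**Compound list**

1 | 4-bromo-2,6-dimethoxyphenol | COc1cc(Br)cc(OC)c1O | starting material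
2 | 6-bromohex-1-ene | C=CCCCCBr | starting material
3 | hex-5-en-1-ylzinc bromide | C=CCCCC[Zn]Br | intermediate
4 | 4-(hex-5-en-1-yl)-2,6-dimethoxyphenol | COc1cc(CCCCC=C)cc(OC)c1O | intermediate
5 | 1-bromo-3-iodo-5-methoxybenzene | COc1cc(Br)cc(I)c1 | starting material
6 | 8-bromooct-1-ene | C=CCCCCCCBr | starting material
7 | oct-7-en-1-ylzinc bromide | C=CCCCCCC[Zn]Br | intermediate
8 | 1-bromo-3-methoxy-5-(oct-7-en-1-yl)benzene | COc1cc(Br)cc(CCCCCCC=C)c1 | intermediate
9 | 5-(hex-5-en-1-yl)-1,3-dimethoxy-2-[3-methoxy-5-(oct-7-en-1-yl)phenoxy]benzene | COc1cc(CCCCCCC=C)cc(Oc2c(OC)cc(CCCCC=C)cc2OC)c1 | intermediate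
10 | 1⁵,3²,3⁶-trimethoxy-2-oxa-1(1,3),3(1,4)-dibenzenacyclopentadecaphan-8-ene (20-membered ring alkene, E/Z mixture, geometry not specified; C=C between the fifth chain carbon from ring B and the seventh from ring A) | COc1cc2cc(c1)Oc1c(OC)cc(cc1OC)CCCCC=CCCCCCC2 | intermediate
11 | 1⁵,3²,3⁶-trimethoxy-2-oxa-1(1,3),3(1,4)-dibenzenacyclopentadecaphane (ring A: C1–O, C3–chain, C5–OMe; ring B: C1–O, C2 and C6 OMe, C4–chain; chain (CH2)12) | COc1cc2cc(c1)Oc1c(OC)cc(cc1OC)CCCCCCCCCCCC2 | intermediate
12 | 2-oxa-1(1,3),3(1,4)-dibenzenacyclopentadecaphane-1⁵,3²,3⁶-triol (ring A: 5-hydroxy-1,3-phenylene; ring B: 2,6-dihydroxy-1,4-phenylene bound to the ether oxygen at C1; chain (CH2)12; 20-membered ring) | Oc1cc2cc(c1)Oc1c(O)cc(cc1O)CCCCCCCCCCCC2 | target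

**Summary**

Total step count: 5. Longest linear sequence: 4 steps (step 1 or step 2, then steps 3, 4 and 5).

**Steps most likely to fail**

Step 4. Intermolecular metathesis may outrun ring closure and give dimers and oligomers, and ruthenium hydrides may shift the terminal double bonds before closure, which would lead to ring-contracted homologues. The fallback sets out from 9 and replaces metathesis by a reductive carbonyl coupling of the same two carbons. Lemieux–Johnson cleavage of both terminal alkenes (OsO4 cat., NaIO4, 2,6-lutidine, dioxane/H2O, rt) should give the dialdehyde 7-{3-[2,6-dimethoxy-4-(5-oxopentyl)phenoxy]-5-methoxyphenyl}heptanal F1. An intramolecular McMurry coupling (TiCl3, Zn(Cu) couple, DME, reflux, slow addition of F1) should then join the two aldehyde carbons on low-valent titanium and deliver the ring alkene 10, where the route resumes with the hydrogenation to 11.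

Step 3. The C–O coupling of the doubly ortho-substituted phenoxide with an unactivated aryl bromide may be slow, so that reduction of the bromide or oxidation of the electron-rich phenol competes. The fallback sets out from 8 and forms the same bond oxidatively at room temperature. Bromine–lithium exchange (n-BuLi, THF, −78 °C), B(OiPr)3 and aqueous HCl should give [3-methoxy-5-(oct-7-en-1-yl)phenyl]boronic acid F2. Chan–Lam coupling of F2 with 4 (Cu(OAc)2, pyridine, 4 Å molecular sieves, CH2Cl2, air, rt), which runs through divalent copper and needs no aryl halide, comes back to the route at 9.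

Step 1. The hex-5-enyl radical formed during zinc insertion may cyclize to cyclopentylmethyl units, the organozinc may be protonated by the phenol, and oxidative addition to the electron-rich bromide may be slow. The fallback sets out from 1 and takes the chain from a diene by polar hydroboration, with a boron reagent that tolerates water and the phenoxide. Monohydroboration of hexa-1,5-diene (large excess) with 9-BBN in THF should give 9-(hex-5-en-1-yl)-9-borabicyclo[3.3.1]nonane F3. B-alkyl Suzuki coupling of F3 with 1 (Pd(OAc)2, SPhos, K3PO4, THF/H2O, 65 °C) comes back to the route at 4.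

**Further compounds**

F1 | step 4 | 7-{3-[2,6-dimethoxy-4-(5-oxopentyl)phenoxy]-5-methoxyphenyl}heptanal | COc1cc(CCCCCCC=O)cc(Oc2c(OC)cc(CCCCC=O)cc2OC)c1
F2 | step 3 | [3-methoxy-5-(oct-7-en-1-yl)phenyl]boronic acid | COc1cc(B(O)O)cc(CCCCCCC=C)c1
F3 | step 1 | 9-(hex-5-en-1-yl)-9-borabicyclo[3.3.1]nonane | C=CCCCCB1C2CCCC1CCC2
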